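## Structural features

The target is a 2,3-dihydro-1,4-benzodioxine: a benzene ring (ring A) fused to a 1,4-dioxane ring (ring B), numbered here so that O1 is bonded to C2 and C8a, and O4 to C3 and C4a. C2 carries a 3,4,5-trimethoxyphenyl group (ring C) and C3 a methyl group. Ring A carries a methoxy group on C5, next to O4, and an (E)-3-oxoprop-1-enyl chain on C7, para to O4 and meta to O1. C2 and C3 are adjacent stereocentres, both S, which places aryl and methyl trans on ring B. The enal is the most fragile group (conjugate addition, base, further olefination), and the benzylic C2–O1 ether next to an electron-rich arene can ionise in strong acid. The real difficulty is to set the absolute and relative configuration of two neighbouring oxygen-bearing sp3 carbons while joining each to the correct oxygen of an unsymmetrical catechol unit (O1 lies next to C8–H, O4 next to the C5 methoxy group). The key step uses the fact that C2 is a CH with three different partners, C3, ring C and O1: it can be a one-carbon unit from dichloromethane inserted between a boron-bound C3 and an aryl Grignard reagent, with boron later exchanged for O1. C3 has the same pattern (CH bonded to methyl, O4 and C2), so one earlier cycle of the same chemistry builds it.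

## Logic of the disconnections

**20 to 19.** The C=C bond of the enal is cut. The enal is the least tolerant group, so it is made last. This leaves an aryl aldehyde and asks the forward step for an E-selective two-carbon olefination that stops after one homologation.

**19 to 17 (through 18).** The O1–C8a aryl–oxygen bond is cut, with the aldehyde masked as its cyclic acetal. Ring B opens to an acyclic alcohol that still holds both stereocentres and an ortho-bromo aryl ether. The forward step must couple a hindered secondary benzylic alkoxide to an electron-rich aryl bromide without touching C2 or C3. The acetal keeps ring A electron-rich, which should also suppress a Smiles-type aryl shift from O4 to the C2 oxygen, and it must then come off under mild acid.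

**17 to 16.** The C2–O1 bond is exchanged for a C2–B bond. Boron at C2 is what allows C2 to be assembled by metallate shifts. The forward oxidation must proceed with retention and faster than loss of the aryloxy group from the neighbouring carbon.

**16 to 10 + 4 + 12 (through 13, 14, 15).** The C2–C3 and C2–aryl bonds are cut, so C2 becomes the carbon of 4. This is the strategic simplification: three components, two skeletal bonds and one stereocentre in one operation. The forward step needs reagent control at C2 from the diol on boron, and tolerance of the aryl bromide and the acetal. The stereochemical bookkeeping was checked along the sequence and is coherent: (S) at the chloride carbon of 6, (R) in 10 after inversion, (1S,2S) in 14 (retention at the migrating carbon, whose descriptor changes only because its neighbour changes), (1S,2S) in 16 after inversion at C2, (1S,2S) in 17, and (2S,3S) in 18 to 20. The design of 10 is kept for these reasons: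
- Bromide, not iodide: an iodide would couple more easily later but is at risk of halogen–metal exchange with the carbenoid and with 12.
- A C2-symmetric diol on boron: 13 and 15 then carry no boron stereocentre.
- A cyclic acetal: it is inert to both organometallic reagents.

Two points of execution are tightened: the carbenoid is preformed so that no alkyllithium meets the aryl bromide, and the zinc and lithium salts are removed before 12 is added.

**12 to 11.** The C–Mg bond is cut back to the aryl bromide; a direct magnesium insertion is required.

**10 to 6 + 8 (through 9).** The O4–C3 bond is cut. This attaches the more hindered catechol oxygen first and unambiguously, and it sets C3 by inversion of a configurationally defined chloride. The forward step asks a phenoxide with two ortho substituents to displace chloride at the boron-bearing carbon.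

**8 to 7.** The acetal is removed retrosynthetically to give the commercial bromophenol aldehyde. The forward acetalisation must cope with a free para-hydroxyl group.

**6 to 3 + 4 (through 5).** The C3–CH3 bond is cut, so C3 is also a carbon of 4 and the methyl group starts on boron. The forward step is the first diol-controlled chloromethylene insertion.

**3 to 1 + 2.** The two B–O bonds are cut to give the boronic acid and the recoverable chiral diol.

## Other disconnections considered

**Alternative 1:** The cut is the O4–C3 bond, with the C3 methyl group traced back to the terminus of a vinyl group. This leads to the allylic aryl ether methyl 4-hydroxy-3-methoxy-5-{[(1R)-1-(3,4,5-trimethoxyphenyl)prop-2-en-1-yl]oxy}benzoate A1. In the forward direction a cobalt hydride would deliver a hydrogen atom to the CH2 terminus, the C3 radical would be oxidised, and the free phenol would capture it to give methyl (2S,3S)-5-methoxy-3-methyl-2-(3,4,5-trimethoxyphenyl)-2,3-dihydro-1,4-benzodioxine-7-carboxylate A2.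
- In its favour: ring B, the methyl group and the second stereocentre would arise in one catalytic step near room temperature. C2 could come from a catalytic enantioselective allylic etherification. An ester is a sturdier spectator than an acetal.
- Against it here: C3 would be set only by the existing C2 centre in the ring closure, so the trans relationship is not assured. A cation-like C3 next to C2–H invites a 1,2-hydride shift to the oxocarbenium ion stabilised by O1 and ring C, which would erase C2. The oxidant needed for turnover meets a free, electron-rich phenol. The etherification leading to A1 must distinguish the two hydroxyl groups of a catechol.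
- Comparison: this plan is the better one in step count to the bicyclic core and in using catalytic rather than stoichiometric chirality. The conversion of the ester of A2 into the enal is of about equal length to the endgame chosen. The chosen plan is stronger in stereochemical security, since each centre comes from reagent control or a stereospecific shift.

**Alternative 2:** The cut removes O4–C3 and C3–C2 together, giving phenol 8, ethyl diazoacetate A4 and 3,4,5-trimethoxybenzaldehyde A5. In the forward direction Rh2(OAc)4 would turn A4 into a carbene, 8 would add to give an oxonium ylide, and A5 held by a chiral phosphoric acid would intercept it. The product would be ethyl (2R,3S)-2-[2-bromo-4-(1,3-dioxolan-2-yl)-6-methoxyphenoxy]-3-hydroxy-3-(3,4,5-trimethoxyphenyl)propanoate A3.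
- In its favour: three simple components, two bonds and both stereocentres in one catalytic step without cryogenic conditions, and the same bromide handle for closing ring B.
- Against it here: C3 of A3 carries an ester where the target needs a methyl group, so about three further operations (reduction, activation, hydride displacement) are needed. Until then the ester makes C3–H acidic under the basic ring closure. Acceptor-only diazo esters tend towards plain O–H insertion, and an electron-rich aldehyde such as A5 is a weak trap. The acid co-catalyst threatens the acetal.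
- Comparison: this plan is the better one in convergence and atom economy of the key event, and equal in the ring-closing endgame. The chosen plan fits the oxidation level of the target (the methyl arrives as a methyl) and is shorter once the ester-to-methyl steps are counted.

**Alternative 3:** The cut removes O1–C2 and O4–C4a, giving the cis-epoxide (2S,3R)-2-methyl-3-(3,4,5-trimethoxyphenyl)oxirane A6 and 4-fluoro-3-hydroxy-5-methoxybenzaldehyde A7. In the forward direction, with Cs2CO3, the phenoxide of A7 would open A6 at the benzylic carbon with inversion. The liberated alkoxide would then displace the fluoride para to the formyl group, giving (2S,3S)-5-methoxy-3-methyl-2-(3,4,5-trimethoxyphenyl)-2,3-dihydro-1,4-benzodioxine-7-carbaldehyde A8, which is the same compound as 19.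
- In its favour: ring B is made in one step and the target lies one olefination further. The aldehyde serves as the activating group and needs no protection. A cis-epoxide maps stereospecifically onto the trans product.
- Against it here: both epoxide carbons are secondary and ring C is only a moderate donor. Attack at the methyl-bearing carbon would therefore compete and, since either alkoxide can close the ring, would give the regioisomer with aryl and methyl exchanged. Cationic character at the benzylic carbon would erode the inversion. Enantiopure A6 needs a (Z)-propenylarene and an epoxidation that does not leak to the trans isomer. The fluoride of A7 sits between two ortho oxygen substituents, and the aldehyde must survive hot carbonate.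
- Comparison: on step economy this is clearly the better plan, and on stereospecificity it is in principle the equal. The chosen plan is stronger on regiochemistry, because its two C–O bonds are made in separate steps by different mechanisms at carbons distinguished by boron. It is also stronger on the source of chirality, which is a recoverable diol.

Key step: step 6

Remark on the chemistry: an (R,R)-1,2-dicyclohexylethane-1,2-diol boronate is assumed to give the (S)-alpha-chloro boronic ester in each chloromethylene insertion, as is usual for this diol.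

## Route

Step 1
Reactants: 1 methylboronic acid; 2 (1R,2R)-1,2-dicyclohexylethane-1,2-diol
Product: 3 (4R,5R)-4,5-dicyclohexyl-2-methyl-1,3,2-dioxaborolane
Conditions: Et2O, 4 Å molecular sieves, rt
Reagents that add atoms: none
Why: Condensation of a boronic acid with a 1,2-diol to the cyclic boronic ester, driven by removal of water; no stereocentre is formed and the diol centres are untouched.

Step 2
Reactants: 3 (4R,5R)-4,5-dicyclohexyl-2-methyl-1,3,2-dioxaborolane; 4 dichloromethane
Product: 6 (4R,5R)-2-[(1S)-1-chloroethyl]-4,5-dicyclohexyl-1,3,2-dioxaborolane, via lithium dichloromethyl(methyl)borate 5 (not isolated)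
Conditions: 4 (excess), n-BuLi, THF, −100 °C; 3; ZnCl2 (THF), −100 °C → rt
Reagents that add atoms: none
Why: Matteson homologation: LiCHCl2 adds to boron to give borate 5, and ZnCl2 promotes the 1,2-shift of the methyl group with loss of one chloride; the (R,R)-diol decides which of the two diastereotopic chlorides leaves, which should give the (S)-chloride that later becomes C3.

Step 3
Reactants: 7 3-bromo-4-hydroxy-5-methoxybenzaldehyde (5-bromovanillin)
Product: 8 2-bromo-4-(1,3-dioxolan-2-yl)-6-methoxyphenol
Conditions: ethylene glycol, TsOH·H2O (cat.), toluene, reflux, Dean–Stark; Et3N before work-up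
Reagents that add atoms: ethane-1,2-diol (ethylene glycol), OCCO
Why: Acid-catalysed acetalisation driven by azeotropic removal of water; the catalyst is neutralised before work-up because the para-hydroxyl group makes this acetal unusually easy to reopen.

Step 4
Reactants: 8 2-bromo-4-(1,3-dioxolan-2-yl)-6-methoxyphenol; 6 (4R,5R)-2-[(1S)-1-chloroethyl]-4,5-dicyclohexyl-1,3,2-dioxaborolane
Product: 10 (4R,5R)-2-{(1R)-1-[2-bromo-4-(1,3-dioxolan-2-yl)-6-methoxyphenoxy]ethyl}-4,5-dicyclohexyl-1,3,2-dioxaborolane, via sodium aryloxide 9 (not isolated)
Conditions: NaH, THF/DMSO, 0 °C; then 6, 0 °C → rt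
Reagents that add atoms: none
Why: Nucleophilic displacement at an alpha-chloro boronic ester: aryloxide 9 adds to boron and then shifts from boron to carbon anti to the departing chloride, so the carbon is inverted and the (S)-chloride should become the (R)-aryloxy centre (the future C3, bonded to O4); the acetal and the aryl bromide are inert to these conditions.

Step 5
Reactants: 11 5-bromo-1,2,3-trimethoxybenzene
Product: 12 (3,4,5-trimethoxyphenyl)magnesium bromide (titrated THF solution)
Conditions: Mg turnings, I2 (cat.), THF, reflux
Reagents that add atoms: magnesium, [Mg]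
Why: Direct insertion of magnesium into an aryl bromide (Grignard reagent formation); the methoxy groups are compatible.

Step 6
Reactants: 10 (4R,5R)-2-{(1R)-1-[2-bromo-4-(1,3-dioxolan-2-yl)-6-methoxyphenoxy]ethyl}-4,5-dicyclohexyl-1,3,2-dioxaborolane; 4 dichloromethane; 12 (3,4,5-trimethoxyphenyl)magnesium bromide
Product: 16 (4R,5R)-2-{(1S,2S)-2-[2-bromo-4-(1,3-dioxolan-2-yl)-6-methoxyphenoxy]-1-(3,4,5-trimethoxyphenyl)propyl}-4,5-dicyclohexyl-1,3,2-dioxaborolane, via lithium dichloromethylborate 13 (not isolated), via alpha-chloro boronic ester 14 (not isolated), via bromomagnesium arylborate 15 (not isolated)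
Conditions: 4, n-BuLi, THF, −100 °C; 10; ZnCl2 (3 equiv, THF), −100 °C → rt; pentane, filtration of salts; then 12 (1.5 equiv), THF, −78 °C → rt; cold NH4Cl work-up, used at once
Reagents that add atoms: none
Why: Preformed LiCHCl2 adds to the trigonal boron of 10 to give borate 13; on warming, ZnCl2 assists the departure of one chloride while C3 migrates from boron to the dichloromethyl carbon with retention at C3, which forms the C3–C2 bond in 14. The C2-symmetric (R,R)-diol makes the two chlorides of 13 diastereotopic and only one can leave without a clash with a cyclohexyl group in the zinc-bridged transition state, which should fix C2 as the (S)-chloride. After the salts are removed, Grignard reagent 12 adds to boron to give borate 15, and the aryl group shifts from boron to C2 with stereospecific inversion, expelling chloride and forming the C2–aryl bond of 16. The closest known reaction type is the Matteson asymmetric homologation of alpha-alkoxy boronic esters of chiral diols followed by Grignard displacement. No ring is closed. The one new stereocentre, C2, is controlled by the boron-bound diol in the first shift and by inversion in the second, while C3 is carried through unchanged. Chemoselectivity against the aryl bromide and the acetal is needed; it is secured because no free n-BuLi is present and aryl Grignard reagents neither exchange with aryl bromides nor open cyclic acetals at or below room temperature. The 1,2-shifts must also outrun beta-elimination of the aryloxide, which the much better leaving ability of the anti-periplanar chloride and the low temperature should secure.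

Step 7
Reactants: 16 (4R,5R)-2-{(1S,2S)-2-[2-bromo-4-(1,3-dioxolan-2-yl)-6-methoxyphenoxy]-1-(3,4,5-trimethoxyphenyl)propyl}-4,5-dicyclohexyl-1,3,2-dioxaborolane
Product: 17 (1S,2S)-2-[2-bromo-4-(1,3-dioxolan-2-yl)-6-methoxyphenoxy]-1-(3,4,5-trimethoxyphenyl)propan-1-ol
Conditions: 30% H2O2, 3 M NaOH, THF, 0 °C → rt
Reagents that add atoms: hydrogen peroxide, OO
Why: Oxidation of a boronic ester: hydroperoxide adds to boron and C2 migrates from boron to oxygen with retention, so the (1S,2S) threo alcohol should result; the fast peroxide shift is expected to outpace base-induced loss of the neighbouring aryloxy group, and diol 2 is released for recovery.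

Step 8
Reactants: 17 (1S,2S)-2-[2-bromo-4-(1,3-dioxolan-2-yl)-6-methoxyphenoxy]-1-(3,4,5-trimethoxyphenyl)propan-1-ol
Product: 19 (2S,3S)-5-methoxy-3-methyl-2-(3,4,5-trimethoxyphenyl)-2,3-dihydro-1,4-benzodioxine-7-carbaldehyde, via benzodioxane acetal 18 (not isolated)
Conditions: CuI (10 mol%), 3,4,7,8-tetramethyl-1,10-phenanthroline (20 mol%), Cs2CO3, toluene, 110 °C, Ar; filtration; then 1 M HCl, THF, rt
Reagents that add atoms: water, O
Why: Intramolecular Ullmann-type C–O coupling of the secondary alkoxide with the ortho aryl bromide closes the six-membered ring B at O1–C8a without touching C2 or C3, so the threo alcohol should give the trans (2S,3S) ring; the electron-rich acetal-bearing ring A disfavours a Smiles-type aryl shift, and mild aqueous acid then hydrolyses the acetal.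

Step 9
Reactants: 19 (2S,3S)-5-methoxy-3-methyl-2-(3,4,5-trimethoxyphenyl)-2,3-dihydro-1,4-benzodioxine-7-carbaldehyde
Product: 20 (2E)-3-[(2S,3S)-5-methoxy-3-methyl-2-(3,4,5-trimethoxyphenyl)-2,3-dihydro-1,4-benzodioxin-7-yl]prop-2-enal (CNP0258373.1)
Conditions: Ph3P=CHCHO (1.2 equiv), toluene, 80 °C
Reagents that add atoms: (triphenylphosphoranylidene)acetaldehyde, O=CC=P(c1ccccc1)(c1ccccc1)c1ccccc1
Why: Wittig olefination with a stabilised formyl ylide, which should give the E-enal; the neutral conditions leave the benzylic ether and both stereocentres untouched.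

## Compound list

1 | methylboronic acid | CB(O)O | starting material
2 | (1R,2R)-1,2-dicyclohexylethane-1,2-diol | O[C@H](C1CCCCC1)[C@H](O)C1CCCCC1 | starting material
3 | (4R,5R)-4,5-dicyclohexyl-2-methyl-1,3,2-dioxaborolane | CB1O[C@H](C2CCCCC2)[C@@H](C2CCCCC2)O1 | intermediate
4 | dichloromethane | ClCCl | starting material
5 | lithium (4R,5R)-4,5-dicyclohexyl-2-(dichloromethyl)-2-methyl-1,3,2-dioxaborolan-2-uide | [Li+].C[B-]1(C(Cl)Cl)O[C@H](C2CCCCC2)[C@@H](C2CCCCC2)O1 | intermediate (not isolated)
6 | (4R,5R)-2-[(1S)-1-chloroethyl]-4,5-dicyclohexyl-1,3,2-dioxaborolane | C[C@@H](Cl)B1O[C@H](C2CCCCC2)[C@@H](C2CCCCC2)O1 | intermediate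
7 | 3-bromo-4-hydroxy-5-methoxybenzaldehyde (5-bromovanillin) | COc1cc(C=O)cc(Br)c1O | starting material
8 | 2-bromo-4-(1,3-dioxolan-2-yl)-6-methoxyphenol | COc1cc(C2OCCO2)cc(Br)c1O | intermediate
9 | sodium 2-bromo-4-(1,3-dioxolan-2-yl)-6-methoxyphenolate | [Na+].COc1cc(C2OCCO2)cc(Br)c1[O-] | intermediate (not isolated)
10 | (4R,5R)-2-{(1R)-1-[2-bromo-4-(1,3-dioxolan-2-yl)-6-methoxyphenoxy]ethyl}-4,5-dicyclohexyl-1,3,2-dioxaborolane | C[C@H](Oc1c(Br)cc(C2OCCO2)cc1OC)B1O[C@H](C2CCCCC2)[C@@H](C2CCCCC2)O1 | intermediate
11 | 5-bromo-1,2,3-trimethoxybenzene | COc1cc(Br)cc(OC)c1OC | starting material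
12 | (3,4,5-trimethoxyphenyl)magnesium bromide | COc1cc([Mg]Br)cc(OC)c1OC | intermediate
13 | lithium (4R,5R)-2-{(1R)-1-[2-bromo-4-(1,3-dioxolan-2-yl)-6-methoxyphenoxy]ethyl}-4,5-dicyclohexyl-2-(dichloromethyl)-1,3,2-dioxaborolan-2-uide | [Li+].C[C@H](Oc1c(Br)cc(C2OCCO2)cc1OC)[B-]1(C(Cl)Cl)O[C@H](C2CCCCC2)[C@@H](C2CCCCC2)O1 | intermediate (not isolated)
14 | (4R,5R)-2-{(1S,2S)-2-[2-bromo-4-(1,3-dioxolan-2-yl)-6-methoxyphenoxy]-1-chloropropyl}-4,5-dicyclohexyl-1,3,2-dioxaborolane | C[C@H](Oc1c(Br)cc(C2OCCO2)cc1OC)[C@@H](Cl)B1O[C@H](C2CCCCC2)[C@@H](C2CCCCC2)O1 | intermediate (not isolated)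
15 | bromomagnesium (4R,5R)-2-{(1S,2S)-2-[2-bromo-4-(1,3-dioxolan-2-yl)-6-methoxyphenoxy]-1-chloropropyl}-4,5-dicyclohexyl-2-(3,4,5-trimethoxyphenyl)-1,3,2-dioxaborolan-2-uide | Br[Mg+].C[C@H](Oc1c(Br)cc(C2OCCO2)cc1OC)[C@@H](Cl)[B-]1(c2cc(OC)c(OC)c(OC)c2)O[C@H](C2CCCCC2)[C@@H](C2CCCCC2)O1 | intermediate (not isolated)
16 | (4R,5R)-2-{(1S,2S)-2-[2-bromo-4-(1,3-dioxolan-2-yl)-6-methoxyphenoxy]-1-(3,4,5-trimethoxyphenyl)propyl}-4,5-dicyclohexyl-1,3,2-dioxaborolane | COc1cc([C@H](B2O[C@H](C3CCCCC3)[C@@H](C3CCCCC3)O2)[C@H](C)Oc2c(Br)cc(C3OCCO3)cc2OC)cc(OC)c1OC | intermediate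
17 | (1S,2S)-2-[2-bromo-4-(1,3-dioxolan-2-yl)-6-methoxyphenoxy]-1-(3,4,5-trimethoxyphenyl)propan-1-ol | COc1cc([C@H](O)[C@H](C)Oc2c(Br)cc(C3OCCO3)cc2OC)cc(OC)c1OC | intermediate
18 | 2-[(2S,3S)-5-methoxy-3-methyl-2-(3,4,5-trimethoxyphenyl)-2,3-dihydro-1,4-benzodioxin-7-yl]-1,3-dioxolane | COc1cc([C@@H]2Oc3cc(C4OCCO4)cc(OC)c3O[C@H]2C)cc(OC)c1OC | intermediate (not isolated)
19 | (2S,3S)-5-methoxy-3-methyl-2-(3,4,5-trimethoxyphenyl)-2,3-dihydro-1,4-benzodioxine-7-carbaldehyde | COc1cc([C@@H]2Oc3cc(C=O)cc(OC)c3O[C@H]2C)cc(OC)c1OC | intermediate
20 | (2E)-3-[(2S,3S)-5-methoxy-3-methyl-2-(3,4,5-trimethoxyphenyl)-2,3-dihydro-1,4-benzodioxin-7-yl]prop-2-enal | COc1cc([C@@H]2Oc3cc(/C=C/C=O)cc(OC)c3O[C@H]2C)cc(OC)c1OC | target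

## Step count and least certain steps

Total step count: 9. Longest linear sequence: 7 steps (1 → 3 → 6 → 10 → 16 → 17 → 19 → 20; steps 1, 2, 4, 6, 7, 8, 9).

**Step 6 (key step).** The most likely failure is loss of the aryloxy group by beta-elimination. Once boron is tetracoordinate (13, 15), or while 14 and 16 stand in the presence of Lewis acid or base, the aryloxide on the neighbouring carbon becomes a competent leaving group. A second risk is erosion at C2 by chloride exchange on 14 if the salts are not removed. A third is sluggish migration of the branched, oxygen-substituted C3 group in the first shift.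
The fallback is boron-free; it sets out from 8 and 12 and returns at 17.
- Mitsunobu etherification of 8 with methyl (R)-lactate (PPh3, DIAD) should give, with inversion, methyl (2S)-2-[2-bromo-4-(1,3-dioxolan-2-yl)-6-methoxyphenoxy]propanoate F1.
- MeNHOMe·HCl and i-PrMgCl convert it into (2S)-2-[2-bromo-4-(1,3-dioxolan-2-yl)-6-methoxyphenoxy]-N-methoxy-N-methylpropanamide F2.
- Addition of 12 gives (2S)-2-[2-bromo-4-(1,3-dioxolan-2-yl)-6-methoxyphenoxy]-1-(3,4,5-trimethoxyphenyl)propan-1-one F3.
- Reduction with LiBH(s-Bu)3 at −78 °C, by Felkin–Anh approach anti to the aryloxy group, should favour the threo alcohol 17.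

The weak points of this detour are the base sensitivity of the alpha-aryloxy carbonyl centre and a diastereoselectivity that rests on substrate control.

**Step 4.** The most likely failure is slow formation of the borate from a weakly basic phenoxide flanked by two ortho substituents. During a slow reaction the liberated chloride can exchange with unreacted 6 and erode the configuration of the future C3.
The fallback sets out from 8 and returns at 10.
- O-alkylation of 8 with racemic 2-bromopropanoic acid (NaH, 2 equiv) gives 2-[2-bromo-4-(1,3-dioxolan-2-yl)-6-methoxyphenoxy]propanoic acid F4.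
- N-hydroxyphthalimide and a carbodiimide give 1,3-dioxoisoindolin-2-yl 2-[2-bromo-4-(1,3-dioxolan-2-yl)-6-methoxyphenoxy]propanoate F5.
- Photoinduced decarboxylative borylation with bis(catecholato)diboron gives 2-{1-[2-bromo-4-(1,3-dioxolan-2-yl)-6-methoxyphenoxy]ethyl}-1,3,2-benzodioxaborole F6.
- Transesterification in the same flask with 2 and Et3N gives 10 together with its epimer (4R,5R)-2-{(1S)-1-[2-bromo-4-(1,3-dioxolan-2-yl)-6-methoxyphenoxy]ethyl}-4,5-dicyclohexyl-1,3,2-dioxaborolane F7, to be removed by chromatography or crystallisation.

This route gives up reagent control at C3 and loses half the material, so it secures supply of 10 but is not an equal replacement.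

**Step 8.** The most likely failure is slow oxidative addition of monovalent copper into an electron-rich, ortho-substituted aryl bromide. Reduction of the C–Br bond or oxidation of the benzylic alkoxide to the ketone could then compete. A change to Pd(OAc)2 with a bulky biaryl phosphine would be the first adjustment of conditions.
The fallback closes ring B from the other side; it sets out from 17 and returns at 19.
- Miyaura borylation (bis(pinacolato)diboron, Pd(dppf)Cl2, KOAc) gives (1S,2S)-2-[4-(1,3-dioxolan-2-yl)-2-methoxy-6-(4,4,5,5-tetramethyl-1,3,2-dioxaborolan-2-yl)phenoxy]-1-(3,4,5-trimethoxyphenyl)propan-1-ol F8.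
- Oxidation (H2O2, NaOH) gives 5-(1,3-dioxolan-2-yl)-2-{[(1S,2S)-1-hydroxy-1-(3,4,5-trimethoxyphenyl)propan-2-yl]oxy}-3-methoxyphenol F9.
- Acid-mediated cyclodehydration (TsOH, CH2Cl2, then water) through the benzylic cation forms the O1–C2 bond and hydrolyses the acetal.

The diequatorial trans isomer is expected to prevail, but this rests on thermodynamic preference and is not stereospecific.

**Step 9.** The most likely failure is a second olefination of the product, which is itself an aldehyde, together with incomplete conversion of the electron-rich aldehyde 19.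
The fallback sets out from 19 and returns at 20.
- Horner–Wadsworth–Emmons reaction with triethyl phosphonoacetate (NaH, THF) gives ethyl (2E)-3-[(2S,3S)-5-methoxy-3-methyl-2-(3,4,5-trimethoxyphenyl)-2,3-dihydro-1,4-benzodioxin-7-yl]prop-2-enoate F10.
- Reduction with i-Bu2AlH gives (2E)-3-[(2S,3S)-5-methoxy-3-methyl-2-(3,4,5-trimethoxyphenyl)-2,3-dihydro-1,4-benzodioxin-7-yl]prop-2-en-1-ol F11.
- Oxidation with MnO2 gives 20.

**Step 3.** The most likely failure is reversal of the acetalisation during work-up or chromatography, because the para-hydroxyl group stabilises the oxocarbenium ion.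
The fallback sets out from 7 and returns at 8.
- Acetylation (Ac2O, pyridine) gives 2-bromo-4-formyl-6-methoxyphenyl acetate F12.
- Acetalisation as in step 3 gives 2-bromo-4-(1,3-dioxolan-2-yl)-6-methoxyphenyl acetate F13.
- Methanolysis (K2CO3, MeOH) gives 8.

## Further compounds

F1 | step 6 | methyl (2S)-2-[2-bromo-4-(1,3-dioxolan-2-yl)-6-methoxyphenoxy]propanoate | C[C@H](Oc1c(Br)cc(C2OCCO2)cc1OC)C(=O)OC
F2 | step 6 | (2S)-2-[2-bromo-4-(1,3-dioxolan-2-yl)-6-methoxyphenoxy]-N-methoxy-N-methylpropanamide | C[C@H](Oc1c(Br)cc(C2OCCO2)cc1OC)C(=O)N(C)OC
F3 | step 6 | (2S)-2-[2-bromo-4-(1,3-dioxolan-2-yl)-6-methoxyphenoxy]-1-(3,4,5-trimethoxyphenyl)propan-1-one | C[C@H](Oc1c(Br)cc(C2OCCO2)cc1OC)C(=O)c1cc(OC)c(OC)c(OC)c1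
F4 | step 4 | 2-[2-bromo-4-(1,3-dioxolan-2-yl)-6-methoxyphenoxy]propanoic acid (racemic) | CC(Oc1c(Br)cc(C2OCCO2)cc1OC)C(=O)O
F5 | step 4 | 1,3-dioxoisoindolin-2-yl 2-[2-bromo-4-(1,3-dioxolan-2-yl)-6-methoxyphenoxy]propanoate (racemic) | CC(Oc1c(Br)cc(C2OCCO2)cc1OC)C(=O)ON1C(=O)c2ccccc2C1=O
F6 | step 4 | 2-{1-[2-bromo-4-(1,3-dioxolan-2-yl)-6-methoxyphenoxy]ethyl}-1,3,2-benzodioxaborole (racemic) | CC(Oc1c(Br)cc(C2OCCO2)cc1OC)B1Oc2ccccc2O1
F7 | step 4 | (4R,5R)-2-{(1S)-1-[2-bromo-4-(1,3-dioxolan-2-yl)-6-methoxyphenoxy]ethyl}-4,5-dicyclohexyl-1,3,2-dioxaborolane | C[C@@H](Oc1c(Br)cc(C2OCCO2)cc1OC)B1O[C@H](C2CCCCC2)[C@@H](C2CCCCC2)O1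
F8 | step 8 | (1S,2S)-2-[4-(1,3-dioxolan-2-yl)-2-methoxy-6-(4,4,5,5-tetramethyl-1,3,2-dioxaborolan-2-yl)phenoxy]-1-(3,4,5-trimethoxyphenyl)propan-1-ol | COc1cc([C@H](O)[C@H](C)Oc2c(B3OC(C)(C)C(C)(C)O3)cc(C3OCCO3)cc2OC)cc(OC)c1OC
F9 | step 8 | 5-(1,3-dioxolan-2-yl)-2-{[(1S,2S)-1-hydroxy-1-(3,4,5-trimethoxyphenyl)propan-2-yl]oxy}-3-methoxyphenol | COc1cc([C@H](O)[C@H](C)Oc2c(O)cc(C3OCCO3)cc2OC)cc(OC)c1OC
F10 | step 9 | ethyl (2E)-3-[(2S,3S)-5-methoxy-3-methyl-2-(3,4,5-trimethoxyphenyl)-2,3-dihydro-1,4-benzodioxin-7-yl]prop-2-enoate | COc1cc([C@@H]2Oc3cc(/C=C/C(=O)OCC)cc(OC)c3O[C@H]2C)cc(OC)c1OC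
F11 | step 9 | (2E)-3-[(2S,3S)-5-methoxy-3-methyl-2-(3,4,5-trimethoxyphenyl)-2,3-dihydro-1,4-benzodioxin-7-yl]prop-2-en-1-ol | COc1cc([C@@H]2Oc3cc(/C=C/CO)cc(OC)c3O[C@H]2C)cc(OC)c1OC
F12 | step 3 | 2-bromo-4-formyl-6-methoxyphenyl acetate | COc1cc(C=O)cc(Br)c1OC(C)=O
F13 | step 3 | 2-bromo-4-(1,3-dioxolan-2-yl)-6-methoxyphenyl acetate | COc1cc(C2OCCO2)cc(Br)c1OC(C)=O
A1 | alternative 1 | methyl 4-hydroxy-3-methoxy-5-{[(1R)-1-(3,4,5-trimethoxyphenyl)prop-2-en-1-yl]oxy}benzoate | COC(=O)c1cc(OC)c(O)c(O[C@H](C=C)c2cc(OC)c(OC)c(OC)c2)c1
A2 | alternative 1 | methyl (2S,3S)-5-methoxy-3-methyl-2-(3,4,5-trimethoxyphenyl)-2,3-dihydro-1,4-benzodioxine-7-carboxylate | COC(=O)c1cc(OC)c2O[C@@H](C)[C@H](c3cc(OC)c(OC)c(OC)c3)Oc2c1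
A3 | alternative 2 | ethyl (2R,3S)-2-[2-bromo-4-(1,3-dioxolan-2-yl)-6-methoxyphenoxy]-3-hydroxy-3-(3,4,5-trimethoxyphenyl)propanoate | CCOC(=O)[C@H](Oc1c(Br)cc(C2OCCO2)cc1OC)[C@@H](O)c1cc(OC)c(OC)c(OC)c1
A4 | alternative 2 | ethyl diazoacetate | CCOC(=O)C=[N+]=[N-]
A5 | alternative 2 | 3,4,5-trimethoxybenzaldehyde | COc1cc(C=O)cc(OC)c1OC
A6 | alternative 3 | (2S,3R)-2-methyl-3-(3,4,5-trimethoxyphenyl)oxirane | C[C@@H]1O[C@@H]1c1cc(OC)c(OC)c(OC)c1
A7 | alternative 3 | 4-fluoro-3-hydroxy-5-methoxybenzaldehyde | COc1cc(C=O)cc(O)c1F
A8 | alternative 3 | (2S,3S)-5-methoxy-3-methyl-2-(3,4,5-trimethoxyphenyl)-2,3-dihydro-1,4-benzodioxine-7-carbaldehyde | COc1cc([C@@H]2Oc3cc(C=O)cc(OC)c3O[C@H]2C)cc(OC)c1OC
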